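The oxolane ring (O1, C2, C3, C4, C5) is read as a lactone with C5 as its carbonyl and then as a γ-aryl butenolide in which C3 is the β-carbon and C4 the α-carbon. A single three-component operation adds a silicon-masked hydroxymethyl group to C3, anti to the C2 aryl group, and traps the enolate at C4 with O-benzylvanillin, so both side-chain carbons arrive in one flask. The precursor is (S)-5-(3,4,5-trimethoxyphenyl)furan-2(5H)-one, reached by lipase resolution, acryloylation and ring-closing metathesis. Dehydration and hydrogenation then reset C4 cis to C3; lactone deoxygenation, Tamao oxidation and debenzylation complete the target.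

Key step: step 6

Assumption: 4-(benzyloxy)-3-methoxybenzaldehyde is a catalogue compound and is bought; if it had to be made, benzylation of vanillin would add one step outside the longest sequence.

Target configuration: (2S,3R,4R), with the C2 aryl group and the C3 CH2OH trans, and the C3 CH2OH and the C4 benzyl group cis.

Step 1
Reactants: 1 3,4,5-trimethoxybenzaldehyde; 2 vinylmagnesium bromide
Product: 3 rac-1-(3,4,5-trimethoxyphenyl)prop-2-en-1-ol
Conditions: 2 (1.2 equiv, THF solution), THF, −20 to 0 °C; aq. NH4Cl
Reagents that add atoms: none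
Why: Grignard 1,2-addition to a non-enolisable aryl aldehyde should give the allylic alcohol cleanly, the new stereocentre being formed racemic and sorted out in step 2.

Step 2
Reactants: 3 rac-1-(3,4,5-trimethoxyphenyl)prop-2-en-1-ol
Product: 4 (S)-1-(3,4,5-trimethoxyphenyl)prop-2-en-1-ol
Conditions: immobilised Candida antarctica lipase B (Novozym 435), vinyl acetate (3 equiv), tert-butyl methyl ether, 30 °C, stopped slightly beyond half conversion; filtration, chromatography
Reagents that add atoms: none
Why: In this lipase-catalysed kinetic resolution by transesterification the enzyme should acetylate the (R)-alcohol (aryl as large, vinyl as medium group, Kazlauskas rule) and leave the (S)-alcohol, whose enantiopurity rises as conversion passes one half.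

Step 3
Reactants: 4 (S)-1-(3,4,5-trimethoxyphenyl)prop-2-en-1-ol; 5 acryloyl chloride
Product: 6 (S)-1-(3,4,5-trimethoxyphenyl)prop-2-en-1-yl prop-2-enoate
Conditions: 5 (1.3 equiv), iPr2NEt (1.6 equiv), CH2Cl2, −20 to 0 °C; chromatography on Et3N-deactivated silica
Reagents that add atoms: none
Why: O-acylation with an acid chloride does not touch the C–O stereocentre, and the cold basic medium should suppress ionisation of the benzylic-allylic ester.

Step 4
Reactants: 6 (S)-1-(3,4,5-trimethoxyphenyl)prop-2-en-1-yl prop-2-enoate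
Product: 7 (S)-5-(3,4,5-trimethoxyphenyl)furan-2(5H)-one
Conditions: second-generation Grubbs catalyst RuCl2(=CHPh)(H2IMes)(PCy3) (5 mol %), CH2Cl2 (0.01 M), 40 °C; rapid filtration through silica, product stored cold and kept free of amines
Reagents that add atoms: none
Why: Ring-closing metathesis of an allyl acrylate closes the five-membered unsaturated lactone with loss of ethene under neutral conditions that should leave the base-labile stereocentre intact.

Step 5
Reactants: 8 (chloromethyl)isopropoxydimethylsilane
Product: 9 (isopropoxydimethylsilyl)methylmagnesium chloride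
Conditions: Mg turnings (1.2 equiv), BrCH2CH2Br (2 mol %), THF, rt to 45 °C; titrated and used as a THF solution
Reagents that add atoms: magnesium, [Mg]
Why: Insertion of magnesium into the primary C–Cl bond is the standard Grignard formation for this hydroxymethyl anion equivalent, and the hindered Si–OiPr group tolerates it.

Step 6
Reactants: 7 (S)-5-(3,4,5-trimethoxyphenyl)furan-2(5H)-one; 9 (isopropoxydimethylsilyl)methylmagnesium chloride; 10 4-(benzyloxy)-3-methoxybenzaldehyde
Product: 12 (3R,4S,5S)-3-[[4-(benzyloxy)-3-methoxyphenyl](hydroxy)methyl]-4-{[dimethyl(propan-2-yloxy)silyl]methyl}-5-(3,4,5-trimethoxyphenyl)oxolan-2-one as both carbinol epimers, via chloromagnesium lactone enolate 11 (not isolated)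
Conditions: 9 (1.4 equiv), CuBr·SMe2 (20 mol %), THF, −78 °C, 7 added over 1 h; then 10 (1.6 equiv), −78 °C; AcOH in THF, then aq. NH4Cl, at −78 °C
Reagents that add atoms: none
Why: Transmetalation of 9 to monovalent copper gives a silylmethylcopper species that adds 1,4 to 7 (C3–CH2 bond), and the chloromagnesium enolate 11 is captured in the same flask by aldehyde 10 in an aldol addition (C4–benzylic carbon bond). The closest known reaction type is the tandem copper-mediated conjugate addition–aldol trapping of γ-substituted butenolides, here with an (alkoxysilyl)methyl Grignard reagent as hydroxymethyl anion equivalent. No ring is closed: the butenolide ring is carried on as the oxolane of the target at lactone oxidation level. The one lasting new stereocentre, C3, is set by the C2 aryl group, which shields its own face of the nearly flat ring so that the arm enters anti to it (2,3-trans); the aldehyde then enters at C4 anti to the new arm, but C4 and the carbinol centre are erased in step 7 and need no control. The step needs conjugate addition to win over 1,2-addition and over removal of the acidic C2–H (which would racemise 7 through its furanolate), and the soft copper reagent, the weakly basic α-silyl nucleophile, −78 °C and slow addition of 7 should secure this. The cold acidic quench is meant to stop retro-aldol cleavage and attack of the aldolate on the Si–OiPr group.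

Step 7
Reactants: 12 aldol adduct (carbinol epimers)
Product: 14 (3E,4S,5S)-3-[4-(benzyloxy)-3-methoxybenzylidene]-4-{[dimethyl(propan-2-yloxy)silyl]methyl}-5-(3,4,5-trimethoxyphenyl)oxolan-2-one, via carbinol mesylate 13 (not isolated)
Conditions: MsCl (1.5 equiv), Et3N (3 equiv), CH2Cl2, 0 °C; then DBU (2 equiv), 0 °C to rt
Reagents that add atoms: none
Why: Mesylation followed by E1cB elimination through the lactone enolate should funnel both carbinol epimers into the conjugated (E)-benzylidene lactone, removing the C4 and carbinol centres and leaving C2 and C3 untouched.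

Step 8
Reactants: 14 (E)-benzylidene lactone
Product: 15 (3R,4S,5S)-3-[4-(benzyloxy)-3-methoxybenzyl]-4-{[dimethyl(propan-2-yloxy)silyl]methyl}-5-(3,4,5-trimethoxyphenyl)oxolan-2-one
Conditions: H2 (1 atm), 10% Pd/C, Ph2S (1 mol %), EtOAc, rt
Reagents that add atoms: none
Why: Heterogeneous syn-hydrogenation should deliver hydrogen to C4 from the face opposite the adjacent C3 silylmethyl arm (held pseudoaxial by allylic strain with the benzylidene aryl group), giving the 3,4-cis lactone, while the sulfide-poisoned catalyst reduces alkenes without hydrogenolysing the benzyl ether or the benzylic lactone C–O bond.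

Step 9
Reactants: 15 3,4-cis lactone
Product: 16 (3R,4S,5S)-3-[4-(benzyloxy)-3-methoxybenzyl]-4-{[dimethyl(propan-2-yloxy)silyl]methyl}-5-(3,4,5-trimethoxyphenyl)oxolan-2-ol (anomer mixture)
Conditions: iBu2AlH (1.2 equiv), CH2Cl2, −78 °C; aq. potassium sodium tartrate
Reagents that add atoms: none
Why: Partial reduction of a γ-lactone with iBu2AlH at −78 °C stops at the aluminium hemiacetal, which gives the lactol on non-basic hydrolysis without disturbing the epimerisable C4 centre.

Step 10
Reactants: 16 lactol
Product: 18 {(2S,3R,4R)-4-[4-(benzyloxy)-3-methoxybenzyl]-2-(3,4,5-trimethoxyphenyl)oxolan-3-yl}methanol, via isopropoxysilyl oxolane 17 (not isolated)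
Conditions: Et3SiH (3 equiv), BF3·OEt2 (1.5 equiv), CH2Cl2, −78 °C, aq. NaHCO3 quench, crude used directly; then KF, KHCO3, 30% H2O2, THF/MeOH (1:1), rt to 40 °C; aq. Na2S2O3
Reagents that add atoms: hydrogen peroxide, OO
Why: Ionic reduction of the lactol through its C5 oxocarbenium ion (no stereocentre is created) followed by Tamao oxidation of the crude silane should give the primary alcohol, and telescoping makes any exchange of isopropoxide on silicon for fluoride or hydroxide harmless because all such silanes are oxidised alike.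

Step 11
Reactants: 18 O-benzyl alcohol
Product: 19 {(2S,3R,4R)-4-(4-hydroxy-3-methoxybenzyl)-2-(3,4,5-trimethoxyphenyl)oxolan-3-yl}methanol
Conditions: H2 (1 atm), 10% Pd/C, EtOAc/EtOH, rt, stopped at full conversion
Reagents that add atoms: none
Why: Catalytic hydrogenolysis cleaves the aryl benzyl ether far faster than the dialkyl benzylic C2–O bond of the oxolane, so the phenol should be released without touching a stereocentre.

Compound list
1 | 3,4,5-trimethoxybenzaldehyde | COc1cc(C=O)cc(OC)c1OC | starting material
2 | vinylmagnesium bromide | C=C[Mg]Br | starting material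
3 | rac-1-(3,4,5-trimethoxyphenyl)prop-2-en-1-ol | C=CC(O)c1cc(OC)c(OC)c(OC)c1 | intermediate
4 | (S)-1-(3,4,5-trimethoxyphenyl)prop-2-en-1-ol | C=C[C@H](O)c1cc(OC)c(OC)c(OC)c1 | intermediate
5 | acryloyl chloride | C=CC(=O)Cl | starting material
6 | (S)-1-(3,4,5-trimethoxyphenyl)prop-2-en-1-yl prop-2-enoate | C=CC(=O)O[C@H](c1cc(OC)c(OC)c(OC)c1)C=C | intermediate
7 | (S)-5-(3,4,5-trimethoxyphenyl)furan-2(5H)-one | O=C1O[C@H](c2cc(OC)c(OC)c(OC)c2)C=C1 | intermediate
8 | (chloromethyl)isopropoxydimethylsilane | CC(C)O[Si](C)(C)CCl | starting material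
9 | (isopropoxydimethylsilyl)methylmagnesium chloride | CC(C)O[Si](C)(C)C[Mg]Cl | intermediate
10 | 4-(benzyloxy)-3-methoxybenzaldehyde | COc1cc(C=O)ccc1OCc1ccccc1 | starting material
11 | chloromagnesium (4S,5S)-4-{[dimethyl(propan-2-yloxy)silyl]methyl}-5-(3,4,5-trimethoxyphenyl)-4,5-dihydrofuran-2-olate (lactone enolate, 4,5-trans) | Cl[Mg]OC1=C[C@H](C[Si](C)(C)OC(C)C)[C@@H](c2cc(OC)c(OC)c(OC)c2)O1 | intermediate
12 | (3R,4S,5S)-3-[[4-(benzyloxy)-3-methoxyphenyl](hydroxy)methyl]-4-{[dimethyl(propan-2-yloxy)silyl]methyl}-5-(3,4,5-trimethoxyphenyl)oxolan-2-one (all-trans ring, carbinol epimers) | COc1cc(C(O)[C@@H]2C(=O)O[C@H](c3cc(OC)c(OC)c(OC)c3)[C@H]2C[Si](C)(C)OC(C)C)ccc1OCc1ccccc1 | intermediate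
13 | methanesulfonate of 12 at the carbinol oxygen | COc1cc(C(OS(C)(=O)=O)[C@@H]2C(=O)O[C@H](c3cc(OC)c(OC)c(OC)c3)[C@H]2C[Si](C)(C)OC(C)C)ccc1OCc1ccccc1 | intermediate
14 | (3E,4S,5S)-3-[4-(benzyloxy)-3-methoxybenzylidene]-4-{[dimethyl(propan-2-yloxy)silyl]methyl}-5-(3,4,5-trimethoxyphenyl)oxolan-2-one | COc1cc(/C=C2/C(=O)O[C@H](c3cc(OC)c(OC)c(OC)c3)[C@H]2C[Si](C)(C)OC(C)C)ccc1OCc1ccccc1 | intermediate
15 | (3R,4S,5S)-3-[4-(benzyloxy)-3-methoxybenzyl]-4-{[dimethyl(propan-2-yloxy)silyl]methyl}-5-(3,4,5-trimethoxyphenyl)oxolan-2-one (3,4-cis, 4,5-trans) | COc1cc(C[C@H]2C(=O)O[C@H](c3cc(OC)c(OC)c(OC)c3)[C@H]2C[Si](C)(C)OC(C)C)ccc1OCc1ccccc1 | intermediate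
16 | (3R,4S,5S)-3-[4-(benzyloxy)-3-methoxybenzyl]-4-{[dimethyl(propan-2-yloxy)silyl]methyl}-5-(3,4,5-trimethoxyphenyl)oxolan-2-ol (anomer mixture) | COc1cc(C[C@H]2C(O)O[C@H](c3cc(OC)c(OC)c(OC)c3)[C@H]2C[Si](C)(C)OC(C)C)ccc1OCc1ccccc1 | intermediate
17 | {[(2S,3S,4R)-4-[4-(benzyloxy)-3-methoxybenzyl]-2-(3,4,5-trimethoxyphenyl)oxolan-3-yl]methyl}dimethyl(propan-2-yloxy)silane | COc1cc(C[C@H]2CO[C@H](c3cc(OC)c(OC)c(OC)c3)[C@H]2C[Si](C)(C)OC(C)C)ccc1OCc1ccccc1 | intermediate
18 | {(2S,3R,4R)-4-[4-(benzyloxy)-3-methoxybenzyl]-2-(3,4,5-trimethoxyphenyl)oxolan-3-yl}methanol | COc1cc(C[C@H]2CO[C@H](c3cc(OC)c(OC)c(OC)c3)[C@H]2CO)ccc1OCc1ccccc1 | intermediate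
19 | {(2S,3R,4R)-4-(4-hydroxy-3-methoxybenzyl)-2-(3,4,5-trimethoxyphenyl)oxolan-3-yl}methanol (2,3-trans, 3,4-cis) | COc1cc(C[C@H]2CO[C@H](c3cc(OC)c(OC)c(OC)c3)[C@H]2CO)ccc1O | target

Total step count: 11. Longest linear sequence: 10 steps (steps 1 to 4 and 6 to 11, from 3,4,5-trimethoxybenzaldehyde); step 5 is a one-step side branch.

Steps most likely to fail

Step 6. The organometallic may remove the acidic C2–H of the butenolide instead of adding to C3, which racemises the material through its furanolate. Transfer of the α-silylalkyl group from copper may also be slow, the enolate may add to unreacted butenolide, and the aldol with the electron-rich aldehyde may be incomplete or reversible. The fallback decouples the two bond formations; it sets out from 7 and comes back at 12. Reagent 9 and CuBr·SMe2 are used with Me3SiCl present at −78 °C, so that chlorosilane-accelerated conjugate addition outruns proton abstraction and stores the enolate as the trimethylsilyl ketene acetal F1. Mild aqueous acid on work-up hydrolyses this to the 4,5-trans lactone F2. Deprotonation of F2 with LiN(iPr)2 in THF at −78 °C gives the lithium enolate F3, which is added to aldehyde 10 and quenched cold to give 12.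

Step 8. Hydrogen delivery to C4 may show poor facial selectivity, because the C2 aryl group lies on the face that must accept hydrogen. The poisoned catalyst may stall on the trisubstituted alkene, and a more active catalyst may cleave the benzylic lactone C–O bond. The fallback sets C4 by protonation instead of hydrogen delivery; it sets out from 14 and comes back at 15. Conjugate reduction of 14 with LiBH(s-Bu)3 in THF at −78 °C places hydride on the benzylic carbon and gives the planar lithium enolate F4. F4 is protonated at −78 °C by 2,6-di-tert-butyl-4-methylphenol from the face away from the C3 silylmethyl arm, which gives the 3,4-cis lactone 15 without any hydrogenolysis risk.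

Step 10. BF3·OEt2 may ionise the benzylic C2–O bond, after which the pendant electron-rich arene can close an aryltetralin by Friedel–Crafts attack. The C5 oxocarbenium ion may lose the C4 proton to an enol ether and scramble C4, and the silicon handle may degrade before oxidation. The fallback replaces oxocarbenium reduction by an SN2 ring closure that uses no Lewis acid; it sets out from 15 and comes back at 18. Excess LiAlH4 in THF (0 °C to reflux) reduces the lactone to the 1,4-diol and the Si–OiPr group to Si–H, giving the diol hydrosilane F5. TsCl in pyridine (0 to 40 °C) sulfonylates the primary hydroxyl selectively to the mono-tosylate F6. The C2 hydroxyl displaces the tosylate in F6 (5-exo-tet, C2–O bond never broken, so C2 is retained) and gives the hydrosilyl oxolane F7. Tamao oxidation of F7 (KF, KHCO3, 30% H2O2, THF/MeOH), which also accepts Si–H silanes, gives 18.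

Further compounds
F1 | step 6 | {[(4S,5S)-4-{[dimethyl(propan-2-yloxy)silyl]methyl}-5-(3,4,5-trimethoxyphenyl)-4,5-dihydrofuran-2-yl]oxy}trimethylsilane (silyl ketene acetal) | C[Si](C)(C)OC1=C[C@H](C[Si](C)(C)OC(C)C)[C@@H](c2cc(OC)c(OC)c(OC)c2)O1
F2 | step 6 | (4S,5S)-4-{[dimethyl(propan-2-yloxy)silyl]methyl}-5-(3,4,5-trimethoxyphenyl)oxolan-2-one | O=C1C[C@H](C[Si](C)(C)OC(C)C)[C@@H](c2cc(OC)c(OC)c(OC)c2)O1
F3 | step 6 | lithium (4S,5S)-4-{[dimethyl(propan-2-yloxy)silyl]methyl}-5-(3,4,5-trimethoxyphenyl)-4,5-dihydrofuran-2-olate | [Li]OC1=C[C@H](C[Si](C)(C)OC(C)C)[C@@H](c2cc(OC)c(OC)c(OC)c2)O1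
F4 | step 8 | lithium (4S,5S)-3-[4-(benzyloxy)-3-methoxybenzyl]-4-{[dimethyl(propan-2-yloxy)silyl]methyl}-5-(3,4,5-trimethoxyphenyl)-4,5-dihydrofuran-2-olate | [Li]OC1=C(Cc2ccc(OCc3ccccc3)c(OC)c2)[C@H](C[Si](C)(C)OC(C)C)[C@@H](c2cc(OC)c(OC)c(OC)c2)O1
F5 | step 10 | (1S,2S,3R)-3-[4-(benzyloxy)-3-methoxybenzyl]-2-[(dimethylsilyl)methyl]-1-(3,4,5-trimethoxyphenyl)butane-1,4-diol | COc1cc(C[C@@H](CO)[C@H](C[SiH](C)C)[C@H](O)c2cc(OC)c(OC)c(OC)c2)ccc1OCc1ccccc1
F6 | step 10 | (2R,3S,4S)-2-[4-(benzyloxy)-3-methoxybenzyl]-3-[(dimethylsilyl)methyl]-4-hydroxy-4-(3,4,5-trimethoxyphenyl)butyl 4-methylbenzenesulfonate | COc1cc(C[C@@H](COS(=O)(=O)c2ccc(C)cc2)[C@H](C[SiH](C)C)[C@H](O)c2cc(OC)c(OC)c(OC)c2)ccc1OCc1ccccc1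
F7 | step 10 | {[(2S,3S,4R)-4-[4-(benzyloxy)-3-methoxybenzyl]-2-(3,4,5-trimethoxyphenyl)oxolan-3-yl]methyl}dimethylsilane | COc1cc(C[C@H]2CO[C@H](c3cc(OC)c(OC)c(OC)c3)[C@H]2C[SiH](C)C)ccc1OCc1ccccc1
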